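**Retrosynthetic overview**

1. The C2-symmetric (2R,2'R) C50 diol is cut at both ring–chain σ-bonds, C6–C7 and C6'–C7' (tetrasubstituted ring-alkene carbon to chain CH). This gives two molecules of a C14 ring enol triflate that already carries the free (E)-4-hydroxy-3-methylbut-2-enyl side chain, and one all-E C22 nonaene bis(pinacol boronate). The coupling is the last step and needs no protecting group.
2. The bis(boronate) comes in one step from commercial C20 crocetindialdehyde by twofold boron–Wittig olefination, which adds C7 and C7' with E geometry.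
3. The ring triflate comes from 2-methylcyclohex-2-enone. Copper-catalysed asymmetric conjugate addition with enolate methylation sets C2 (R) and the C1 gem-dimethyl group; alkene shift, methylation at the future C5, enol triflation, cross-metathesis with methacrolein and reduction complete it.
4. Enabling feature: in each ring, C6 lies between quaternary C1 (gem-dimethyl, no hydrogen) and methyl-bearing C5, so a C6 ketone can enolise only toward C5 and gives a single tetrasubstituted C5=C6 enol triflate. With the C2 axis through C15=C15', both hindered sp2–sp2 junctions can be made by one palladium coupling event that runs twice in one flask.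
5. Ring order: no ring is formed in the route; both cyclohexene rings are carried from the cyclohexenone starting material.

Key step: step 8

Remark: carotenoid numbering is used for the target and systematic locants for the intermediates. All-E crocetindialdehyde, bis[(pinacolato)boryl]methane and the chiral imidazolinium NHC precursor of step 1 are taken as purchasable, and all polyene steps are run under argon in dim light.

**Route**

Step 1
Reactants: 1 2-methylcyclohex-2-en-1-one; 2 but-3-en-1-ylmagnesium bromide
Product: 4 (R)-3-(but-3-en-1-yl)-2,2-dimethylcyclohexan-1-one, via bromomagnesium enolate 3 (not isolated)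
Conditions: Cu(OTf)2 (3 mol %), chiral hydroxyalkyl-imidazolinium NHC precursor (4 mol %), Et2O, 0 °C; then MeI, DMPU, 0 °C → rt
Reagents that add atoms: iodomethane (CI)
Why: Copper-catalysed asymmetric conjugate addition of a primary alkyl Grignard reagent to an α-substituted cyclohexenone (the ligand antipode is chosen so that the butenyl group adds to the enone face that gives the (R) centre, the future C2), followed by C-methylation of the regiodefined magnesium enolate, which builds the gem-dimethyl carbon (future C1) without a further stereocentre.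

Step 2
Reactants: 4 (R)-3-(but-3-en-1-yl)-2,2-dimethylcyclohexan-1-one
Product: 5 (R)-3-[(E)-but-2-en-1-yl]-2,2-dimethylcyclohexan-1-one
Conditions: Pd(dba)2 (1 mol %), P(tBu)3 (1 mol %), iPrCOCl (1 mol %), toluene, 50 °C
Reagents that add atoms: none
Why: Olefin isomerisation by a palladium hydride formed in the flask (insertion/β-hydride elimination) should move the terminal double bond by one position under kinetic control to the (E)-2-alkene, whose geometry does not matter because step 5 consumes it, while the ketone and the remote stereocentre are untouched.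

Step 3
Reactants: 5 (R)-3-[(E)-but-2-en-1-yl]-2,2-dimethylcyclohexan-1-one
Product: 7 (3R,6RS)-3-[(E)-but-2-en-1-yl]-2,2,6-trimethylcyclohexan-1-one, via lithium enolate 6 (not isolated)
Conditions: LiN(iPr)2 (1.1 equiv), THF, −78 °C; MeI, −78 → 0 °C
Reagents that add atoms: iodomethane (CI)
Why: Kinetic enolate alkylation in which the ketone can be deprotonated only at C6 because C2 is quaternary, the epimer mixture at the new C6 centre (future C5) being erased in step 4.

Step 4
Reactants: 7 (3R,6RS)-3-[(E)-but-2-en-1-yl]-2,2,6-trimethylcyclohexan-1-one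
Product: 9 (R)-5-[(E)-but-2-en-1-yl]-2,6,6-trimethylcyclohex-1-en-1-yl trifluoromethanesulfonate, via lithium enolate 8 (not isolated)
Conditions: LiN(iPr)2 (1.2 equiv), THF, −78 → 0 °C; PhNTf2, 0 °C → rt
Reagents that add atoms: N-phenylbis(trifluoromethanesulfonimide) (O=S(=O)(N(c1ccccc1)S(=O)(=O)C(F)(F)F)C(F)(F)F)
Why: Enol triflate formation from the only possible enolate (the other α-carbon is quaternary) by O-sulfonylation, as known for 2,2,6-trimethylcyclohexanone, with the side-chain-bearing stereocentre remote from the enolate.

Step 5
Reactants: 9 (R)-5-[(E)-but-2-en-1-yl]-2,6,6-trimethylcyclohex-1-en-1-yl trifluoromethanesulfonate; 10 methacrolein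
Product: 11 (R)-2,6,6-trimethyl-5-[(E)-3-methyl-4-oxobut-2-en-1-yl]cyclohex-1-en-1-yl trifluoromethanesulfonate
Conditions: 10 (10 equiv), second-generation Hoveyda–Grubbs catalyst (5 mol %), CH2Cl2, 40 °C
Reagents that add atoms: none
Why: Olefin cross-metathesis of the 1,2-disubstituted alkene with the electron-poor 1,1-disubstituted partner should give the (E)-2-methyl enal under thermodynamic control with loss of propene, the tetrasubstituted enol triflate double bond being too hindered to engage the ruthenium carbene.

Step 6
Reactants: 11 (R)-2,6,6-trimethyl-5-[(E)-3-methyl-4-oxobut-2-en-1-yl]cyclohex-1-en-1-yl trifluoromethanesulfonate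
Product: 12 (R)-5-[(E)-4-hydroxy-3-methylbut-2-en-1-yl]-2,6,6-trimethylcyclohex-1-en-1-yl trifluoromethanesulfonate
Conditions: NaBH4, CeCl3·7H2O, MeOH, −20 °C
Reagents that add atoms: none
Why: Luche 1,2-reduction of the enal should give the (E)-allylic alcohol without touching the enol triflate or the geometry of the trisubstituted alkene.

Step 7
Reactants: 13 crocetindialdehyde; 14 bis[(pinacolato)boryl]methane
Product: 17 all-E C22 nonaene-1,18-diyl bis(pinacol boronate), via lithiated bis(boryl)methane 15 (not isolated), via mono-olefinated boronate aldehyde 16 (not isolated)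
Conditions: 14 (2.4 equiv), lithium 2,2,6,6-tetramethylpiperidide (2.4 equiv), THF, 0 °C; then 13, −78 °C → rt, dark
Reagents that add atoms: none
Why: Boron–Wittig olefination in which the α-boryl carbanion adds 1,2 to each aldehyde and stereoselective syn B–O elimination from the β-alkoxy gem-diboronate should give the (E)-alkenyl boronate at both ends, as established for aldehydes including enals, which extends the C20 chain by C7 and C7'.

Step 8
Reactants: 12 (R)-5-[(E)-4-hydroxy-3-methylbut-2-en-1-yl]-2,6,6-trimethylcyclohex-1-en-1-yl trifluoromethanesulfonate; 17 all-E C22 nonaene-1,18-diyl bis(pinacol boronate)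
Product: 19 (2R,2'R)-2,2'-bis[(E)-4-hydroxy-3-methylbut-2-en-1-yl]-β,β-carotene, via mono-coupled C36 alkenylboronate 18 (not isolated)
Conditions: 12 (2.2 equiv), Pd(PPh3)4 (10 mol %), TlOEt (4 equiv), THF–H2O (4:1), degassed, dark, 23 °C
Reagents that add atoms: none
Why: Twofold Suzuki–Miyaura coupling: zerovalent palladium inserts into the C6–OTf bond of 12, the (E)-alkenyl boronate terminus of 17 (C7), activated by TlOH formed from TlOEt and water, transmetalates, and reductive elimination forms the C6–C7 bond; the resulting C36 alkenylboronate 18 then couples in the same flask through its C7'–B end with a second molecule of 12, so the closing event joins the C14 ring unit to the ring-bearing C36 polyene and should deliver the complete C50 undecaene as the free diol. The closest known reaction type is the thallium-base-accelerated Suzuki coupling of 2,6,6-trimethylcyclohex-1-enyl triflate with dienyl- and polyenylboron reagents that makes the C6–C7 bond of retinoids, together with twofold palladium couplings of bis-metalated polyenes used for symmetrical carotenoids. No ring is closed and no stereocentre is created: C2 and C2' come unchanged from step 1, and because two enantioenriched halves are joined, the minor enantiomer of 12 should end up mostly in the meso diastereomer, which raises the enantiomeric purity of the C2-symmetric product. The selectivities needed are a single position for each ring double bond, secured because quaternary C1 leaves C5=C6 as the only possible enol triflate, and E geometry at C7=C8 and C7'=C8', secured by the stereodefined boronate and by stereoretentive transmetalation and reductive elimination. Coupling must also outrun protodeboronation and isomerisation of the polyenyl boronate, which the fast room-temperature thallium-hydroxide-promoted transmetalation, exclusion of light and oxygen and a slight excess of 12 are meant to secure, while the free allylic hydroxyl groups do not interfere.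

**Compound list**

1 | 2-methylcyclohex-2-en-1-one | CC1=CCCCC1=O | starting material
2 | but-3-en-1-ylmagnesium bromide | C=CCC[Mg]Br | starting material
3 | bromomagnesium (R)-3-(but-3-en-1-yl)-2-methylcyclohex-1-en-1-olate (formed in the flask, not isolated) | Br[Mg]OC1=C(C)[C@@H](CCC=C)CCC1 | intermediate
4 | (R)-3-(but-3-en-1-yl)-2,2-dimethylcyclohexan-1-one | O=C1C(C)(C)[C@@H](CCC=C)CCC1 | intermediate
5 | (R)-3-[(E)-but-2-en-1-yl]-2,2-dimethylcyclohexan-1-one (E expected as the main isomer) | O=C1C(C)(C)[C@@H](C/C=C/C)CCC1 | intermediate
6 | lithium (R)-5-[(E)-but-2-en-1-yl]-6,6-dimethylcyclohex-1-en-1-olate (formed in the flask, not isolated) | [Li]OC1=CCC[C@H](C/C=C/C)C1(C)C | intermediate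
7 | (3R,6RS)-3-[(E)-but-2-en-1-yl]-2,2,6-trimethylcyclohexan-1-one (C6 epimers) | O=C1C(C)(C)[C@@H](C/C=C/C)CCC1C | intermediate
8 | lithium (R)-5-[(E)-but-2-en-1-yl]-2,6,6-trimethylcyclohex-1-en-1-olate (formed in the flask, not isolated) | [Li]OC1=C(C)CC[C@H](C/C=C/C)C1(C)C | intermediate
9 | (R)-5-[(E)-but-2-en-1-yl]-2,6,6-trimethylcyclohex-1-en-1-yl trifluoromethanesulfonate | CC1=C(OS(=O)(=O)C(F)(F)F)C(C)(C)[C@@H](C/C=C/C)CC1 | intermediate
10 | methacrolein (2-methylprop-2-enal) | CC(=C)C=O | starting material
11 | (R)-2,6,6-trimethyl-5-[(E)-3-methyl-4-oxobut-2-en-1-yl]cyclohex-1-en-1-yl trifluoromethanesulfonate | CC1=C(OS(=O)(=O)C(F)(F)F)C(C)(C)[C@@H](C/C=C(\C)C=O)CC1 | intermediate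
12 | (R)-5-[(E)-4-hydroxy-3-methylbut-2-en-1-yl]-2,6,6-trimethylcyclohex-1-en-1-yl trifluoromethanesulfonate | CC1=C(OS(=O)(=O)C(F)(F)F)C(C)(C)[C@@H](C/C=C(\C)CO)CC1 | intermediate
13 | crocetindialdehyde, (2E,4E,6E,8E,10E,12E,14E)-2,6,11,15-tetramethylhexadeca-2,4,6,8,10,12,14-heptaenedial | O=C/C(C)=C/C=C/C(C)=C/C=C/C=C(C)/C=C/C=C(C)/C=O | starting material
14 | bis[(pinacolato)boryl]methane, 2,2'-methylenebis(4,4,5,5-tetramethyl-1,3,2-dioxaborolane) | CC1(C)OB(CB2OC(C)(C)C(C)(C)O2)OC1(C)C | starting material
15 | lithio-bis(4,4,5,5-tetramethyl-1,3,2-dioxaborolan-2-yl)methane (formed in the flask, not isolated) | [Li]C(B1OC(C)(C)C(C)(C)O1)B1OC(C)(C)C(C)(C)O1 | intermediate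
16 | (2E,4E,6E,8E,10E,12E,14E,16E)-2,6,11,15-tetramethyl-17-(4,4,5,5-tetramethyl-1,3,2-dioxaborolan-2-yl)heptadeca-2,4,6,8,10,12,14,16-octaenal (formed in the flask, not isolated) | CC1(C)OB(/C=C/C(C)=C/C=C/C(C)=C/C=C/C=C(C)/C=C/C=C(C)/C=O)OC1(C)C | intermediate
17 | 2,2'-[(1E,3E,5E,7E,9E,11E,13E,15E,17E)-3,7,12,16-tetramethyloctadeca-1,3,5,7,9,11,13,15,17-nonaene-1,18-diyl]bis(4,4,5,5-tetramethyl-1,3,2-dioxaborolane) | CC1(C)OB(/C=C/C(C)=C/C=C/C(C)=C/C=C/C=C(C)/C=C/C=C(C)/C=C/B2OC(C)(C)C(C)(C)O2)OC1(C)C | intermediate
18 | mono-coupled C36 alkenylboronate: ring unit of 12 joined at C6 to C7 of the all-E nonaene, far end (E)-CH=CH–B(pin) (formed in the flask, not isolated) | CC1=C(/C=C/C(C)=C/C=C/C(C)=C/C=C/C=C(C)/C=C/C=C(C)/C=C/B2OC(C)(C)C(C)(C)O2)C(C)(C)[C@@H](C/C=C(\C)CO)CC1 | intermediate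
19 | (2R,2'R)-2,2'-bis[(E)-4-hydroxy-3-methylbut-2-en-1-yl]-β,β-carotene (all-E) | CC1=C(/C=C/C(C)=C/C=C/C(C)=C/C=C/C=C(C)/C=C/C=C(C)/C=C/C2=C(C)CC[C@H](C/C=C(\C)CO)C2(C)C)C(C)(C)[C@@H](C/C=C(\C)CO)CC1 | target

**Totals**

Total step count: 8. Longest linear sequence: 7 steps (steps 1 to 6, then step 8).

**Steps most likely to fail**

Step 8. Oxidative addition and transmetalation at the doubly flanked C6 position may be slow, so that protodeboronation, homocoupling and E/Z isomerisation of the polyenyl boronate compete and the second coupling stops at the mono-coupled stage. The fallback sets out from 12 and 13 and comes back at 19. It replaces the sp2–sp2 coupling by carbonylation and a Wittig olefination at C7=C8. Palladium-catalysed reductive carbonylation of 12 (Pd(OAc)2, dppp, CO, Et3SiH, Et3N, DMF, 70 °C) should give (R)-5-[(E)-4-hydroxy-3-methylbut-2-en-1-yl]-2,6,6-trimethylcyclohex-1-ene-1-carbaldehyde F1, in which C7 is the formyl carbon. Reduction of 13 (NaBH4, MeOH/THF) should give the C20 heptaene-1,16-diol F2, which PPh3·HBr in MeOH should convert into the C20 bis(triphenylphosphonium) dibromide F3. Twofold Wittig reaction of F3 with F1 (NaOMe, MeOH/CH2Cl2), followed by thermal equilibration of Z isomers in hot heptane, should give 19.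

Step 2. The palladium hydride may walk the double bond past the 2-position or leave terminal alkene, giving positional isomers that cannot be separated. The fallback sets out from 1 and comes back at 5. It installs an allyl group by a [3,3]-sigmatropic route. Catalytic enantioselective allylboration of the carbonyl group of 1 (allyldiisopropoxyborane, chiral 3,3'-dibromo-BINOL catalyst, antipode chosen for the (R) carbinol) should give (R)-1-allyl-2-methylcyclohex-2-en-1-ol F4. Anionic oxy-Cope rearrangement (KH, 18-crown-6, THF) should move the allyl group suprafacially from C1 to C3, carrying the carbinol configuration into the new centre and giving potassium (R)-3-allyl-2-methylcyclohex-1-en-1-olate F5. Methylation of F5 in the same flask (MeI) should give (R)-3-allyl-2,2-dimethylcyclohexan-1-one F6. Cross-metathesis of F6 with (Z)-but-2-ene (second-generation Grubbs catalyst, CH2Cl2) should give 5.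

Step 7. Twofold olefination of the sparingly soluble dialdehyde may stay incomplete, vinylogous deprotonation may compete, and E selectivity or the C–B bonds may be lost during isolation of the polyenyl bis(boronate). The fallback sets out from 13 and comes back at 17. Seyferth–Gilbert homologation with dimethyl (1-diazo-2-oxopropyl)phosphonate (K2CO3, MeOH) should give the C22 heptaene-1,17-diyne F7. Zirconium-catalysed syn-hydroboration of both terminal alkynes (pinacolborane, Cp2Zr(H)Cl cat., Et3N) should give 17, with the E geometry fixed by syn addition.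

**Further compounds**

F1 | step 8 | (R)-5-[(E)-4-hydroxy-3-methylbut-2-en-1-yl]-2,6,6-trimethylcyclohex-1-ene-1-carbaldehyde | CC1=C(C=O)C(C)(C)[C@@H](C/C=C(\C)CO)CC1
F2 | step 8 | (2E,4E,6E,8E,10E,12E,14E)-2,6,11,15-tetramethylhexadeca-2,4,6,8,10,12,14-heptaene-1,16-diol | OC/C(C)=C/C=C/C(C)=C/C=C/C=C(C)/C=C/C=C(C)/CO
F3 | step 8 | [(2E,4E,6E,8E,10E,12E,14E)-2,6,11,15-tetramethylhexadeca-2,4,6,8,10,12,14-heptaene-1,16-diyl]bis(triphenylphosphonium) dibromide | [Br-].[Br-].C(/C(C)=C/C=C/C(C)=C/C=C/C=C(C)/C=C/C=C(C)/C[P+](c1ccccc1)(c1ccccc1)c1ccccc1)[P+](c1ccccc1)(c1ccccc1)c1ccccc1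
F4 | step 2 | (R)-1-allyl-2-methylcyclohex-2-en-1-ol | C=CC[C@]1(O)CCCC=C1C
F5 | step 2 | potassium (R)-3-allyl-2-methylcyclohex-1-en-1-olate | [K]OC1=C(C)[C@@H](CC=C)CCC1
F6 | step 2 | (R)-3-allyl-2,2-dimethylcyclohexan-1-one | O=C1C(C)(C)[C@@H](CC=C)CCC1
F7 | step 7 | (3E,5E,7E,9E,11E,13E,15E)-3,7,12,16-tetramethyloctadeca-3,5,7,9,11,13,15-heptaene-1,17-diyne | C#C/C(C)=C/C=C/C(C)=C/C=C/C=C(C)/C=C/C=C(C)/C#C
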